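The route is built on cutting the C2–C3 bond of the cis-2,3-dihydrobenzofuran. C2 is the benzylic O–CH carbon that bears ring D, and C3 is the ring C benzylic carbon with the CH2OH arm. C3 can therefore come from an aryl(ester)carbene and C2 from an aryl benzyl ether C–H bond. A chiral dirhodium carboxylate converts the ring C aryldiazoacetate 22, whose ortho oxygen carries the ring D benzyl group, into the cis ester 23 in one operation that closes the ring and sets both stereocentres. Compound 22 already holds the enantiopure furofuran (menthyloxybutenolide route) and a ring B bromide, the handle for the later arylacetyl Evans aldol that installs ring A.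

Key step: step 17

Assumption: Rh2(R-PTTL)4 is taken to be the catalyst antipode that gives the (2S,3R) cis ester 23; if the sense of induction is the opposite one, Rh2(S-PTTL)4 is used in the same way.

Abbreviations used in names: Men = (1R,2S,5R)-2-isopropyl-5-methylcyclohexyl; ArB = 3-bromo-5-methoxy-4-(triisopropylsilyloxy)phenyl; ArD = 3-methoxy-4-(triisopropylsilyloxy)phenyl (rings A and D in silylated form); ArC = 3-allyl-5-methoxy-4-(ArD-methoxy)phenyl; FF = (1S,3aR,4S,6aR)-tetrahydro-1H,3H-furo[3,4-c]furan-1,4-diyl. The ring D phenol is carried as the TIPS ether so that it survives DBU, Me3SnOH and LiBH4.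

Step 1
Reactants: 1 5-hydroxy-2(5H)-furanone; 2 (−)-menthol
Product: 3 (5R)-5-(MenO)furan-2(5H)-one
Conditions: CSA (cat.), toluene, reflux, Dean–Stark; crystallisation from petroleum ether, mother liquor re-equilibrated with CSA
Reagents that add atoms: none
Why: Acid-catalysed acetal exchange gives both C5 epimers, which interconvert through the oxocarbenium ion, and the crystalline (5R) epimer is drawn out of the equilibrium (crystallisation-induced epimerisation).

Step 2
Reactants: 4 vanillin
Product: 5 4-(allyloxy)-3-methoxybenzaldehyde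
Conditions: allyl bromide, K2CO3, acetone, reflux
Reagents that add atoms: allyl bromide, C=CCBr
Why: Williamson etherification of the phenoxide with a reactive allylic halide.

Step 3
Reactants: 5 4-(allyloxy)-3-methoxybenzaldehyde
Product: 6 3-allyl-4-hydroxy-5-methoxybenzaldehyde
Conditions: N,N-diethylaniline, 200 °C
Reagents that add atoms: none
Why: Aromatic Claisen rearrangement delivers the allyl group to the only free ortho position and tautomerisation restores the phenol.

Step 4
Reactants: 6 3-allyl-4-hydroxy-5-methoxybenzaldehyde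
Product: 7 2-(3-allyl-4-hydroxy-5-methoxyphenyl)-1,3-dithiane
Conditions: HS(CH2)3SH, BF3·OEt2 (0.2 equiv), CH2Cl2, 0 °C to rt
Reagents that add atoms: propane-1,3-dithiol, SCCCS
Why: Lewis-acid-catalysed dithioacetalisation of the aldehyde (Corey–Seebach dithiane), to which the phenol and the allyl group are inert.

Step 5
Reactants: 4 vanillin
Product: 8 3-methoxy-4-(triisopropylsilyloxy)benzaldehyde
Conditions: TIPSCl, imidazole, DMF, rt
Reagents that add atoms: chlorotriisopropylsilane, CC(C)[Si](Cl)(C(C)C)C(C)C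
Why: Imidazole-promoted O-silylation of the phenol; the same aldehyde later serves as the source of ring D (step 6) and of ring A (step 23).

Step 6
Reactants: 8 3-methoxy-4-(triisopropylsilyloxy)benzaldehyde
Product: 9 [3-methoxy-4-(triisopropylsilyloxy)phenyl]methanol
Conditions: NaBH4, MeOH/THF, 0 °C
Reagents that add atoms: none
Why: Borohydride reduction of the aldehyde, which leaves the aryl silyl ether untouched.

Step 7
Reactants: 7 2-(3-allyl-4-hydroxy-5-methoxyphenyl)-1,3-dithiane; 9 [3-methoxy-4-(triisopropylsilyloxy)phenyl]methanol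
Product: 10 2-ArC-1,3-dithiane
Conditions: PPh3, DIAD, THF, 0 °C to rt
Reagents that add atoms: none
Why: Mitsunobu etherification of the phenol with the primary benzylic alcohol under neutral conditions installs the ring D benzyl ether without passing through the labile p-silyloxybenzyl halide.

Step 8
Reactants: 11 5-bromovanillin
Product: 12 3-bromo-5-methoxy-4-(triisopropylsilyloxy)benzaldehyde (ArB–CHO)
Conditions: TIPSCl, imidazole, DMAP (cat.), DMF, 40 °C
Reagents that add atoms: chlorotriisopropylsilane, CC(C)[Si](Cl)(C(C)C)C(C)C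
Why: O-Silylation of the hindered phenol; the bromide is kept away from butyllithium by using this ring as the aldehyde partner of step 9.

Step 9
Reactants: 10 2-ArC-1,3-dithiane; 3 (5R)-5-(MenO)furan-2(5H)-one; 12 ArB–CHO
Product: 15 (3S,4R,5R)-3-[ArB(hydroxy)methyl]-4-(2-ArC-1,3-dithian-2-yl)-5-(MenO)dihydrofuran-2(3H)-one (both carbinol epimers), via lithiated dithiane 13 (not isolated), via lactone lithium enolate 14 (not isolated)
Conditions: n-BuLi, THF, −78 °C; then 3, −78 °C; then 12, −78 to −50 °C; aq NH4Cl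
Reagents that add atoms: none
Why: Tandem Michael addition–aldol of a Corey–Seebach acyl-anion equivalent: the soft 2-aryl-dithianyl anion should add 1,4 to the butenolide on the face opposite the C5 menthyloxy group (setting C4 as R), and the lactone enolate should take up aldehyde 12 trans to the new C4 substituent (setting C3 as S), the carbinol carbon forming as an epimer mixture that step 12 erases.

Step 10
Reactants: 15 tandem adduct
Product: 16 (3S,4R,5R)-4-(ArC-carbonyl)-3-[ArB(hydroxy)methyl]-5-(MenO)dihydrofuran-2(3H)-one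
Conditions: MeI, CaCO3, MeCN/H2O (9:1), 45 °C
Reagents that add atoms: water, O
Why: Alkylative dithiane hydrolysis: S-methylation turns sulfur into a leaving group and water delivers the aryl ketone without the mercury salts that would attack the allyl group, while C4, now α to the ketone, keeps the favoured all-trans arrangement.

Step 11
Reactants: 16 keto lactone
Product: 17 (2R,3R)-1-ArC-4-ArB-2,3-bis(hydroxymethyl)butane-1,4-diol (epimer mixture at C1 and C4)
Conditions: LiAlH4, THF, 0 °C to rt; aq potassium sodium tartrate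
Reagents that add atoms: none
Why: Hydride reduction of the ketone, of the lactone and of the aldehyde released when the menthyl hemiacetal collapses gives the tetraol and frees menthol, the aryl bromide and aryl silyl ethers being inert at this temperature.

Step 12
Reactants: 17 tetraol
Product: 18 1-ArC-4-ArB-FF, the (1S,3aR,4S,6aR) diexo furofuran
Conditions: CSA (0.2 equiv), 4 Å MS, CH2Cl2, 0 °C; Et3N quench
Reagents that add atoms: none
Why: Acid-catalysed double cycloetherification (SN1): each p-oxygenated benzylic alcohol ionises to a quinone-methide-like cation that is captured 5-exo by the primary hydroxyl of the other branch on the convex face, so both aryl groups end up exo whatever the carbinol configuration and the bridgeheads set in step 9 fix the absolute sense; the aryl benzyl ether should ionise far more slowly than the benzylic alcohols.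

Step 13
Reactants: 18 allyl furofuran
Product: 19 arylacetaldehyde (18 with CH2CHO in place of allyl)
Conditions: OsO4 (2 mol %), NaIO4, 2,6-lutidine, dioxane/H2O (3:1), rt
Reagents that add atoms: osmium tetroxide, O=[Os](=O)(=O)=O; sodium periodate (terminal oxidant), [Na+].[O-]I(=O)(=O)=O
Why: Lemieux–Johnson dihydroxylation and glycol cleavage of the terminal alkene, which is the only alkene present once the dithiane sulfur has gone.

Step 14
Reactants: 19 arylacetaldehyde
Product: 20 arylacetic acid (18 with CH2CO2H in place of allyl)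
Conditions: NaClO2, NaH2PO4, 2-methyl-2-butene, t-BuOH/H2O, 0 °C to rt
Reagents that add atoms: sodium chlorite, [Na+].[O-]Cl=O
Why: Pinnick oxidation, in which the alkene scavenger removes hypochlorous acid before it can chlorinate the electron-rich rings.

Step 15
Reactants: 20 arylacetic acid
Product: 21 methyl arylacetate (18 with CH2CO2Me in place of allyl)
Conditions: Me3SiCHN2, MeOH/toluene (1:4), 0 °C
Reagents that add atoms: trimethylsilyldiazomethane, C[Si](C)(C)C=[N+]=[N-]
Why: O-Methylation of the carboxylic acid by a diazomethane equivalent under neutral conditions that spare the silyl ethers.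

Step 16
Reactants: 21 methyl arylacetate
Product: 22 methyl 2-diazo-2-aryl-acetate on ring C, ortho to the ring D benzyl ether (precursor of the key step)
Conditions: p-ABSA, DBU, MeCN, 0 °C to rt
Reagents that add atoms: 4-acetamidobenzenesulfonyl azide, CC(=O)Nc1ccc(cc1)S(=O)(=O)N=[N+]=[N-]
Why: Regitz diazo transfer from the sulfonyl azide to the arylacetate enolate, the standard entry to aryldiazoacetates.

Step 17
Reactants: 22 ring C aryldiazoacetate
Product: 23 methyl (2S,3R)-cis-7-methoxy-2-ArD-5-(4-ArB-FF-1-yl)-2,3-dihydro-1-benzofuran-3-carboxylate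
Conditions: Rh2(R-PTTL)4 (2 mol %), toluene, −60 °C, slow addition of 22
Reagents that add atoms: none
Why: Rh2(R-PTTL)4 (divalent rhodium) expels N2 from 22 and the resulting donor–acceptor rhodium carbene inserts into one of the two diastereotopic O–CH2 hydrogens of the ring D benzyl ether through a concerted, hydride-transfer-like three-centre transition state, forming the C2–C3 bond. The closest known reaction type is the chiral dirhodium carboxylate-catalysed cyclisation of methyl 2-(2-benzyloxyphenyl)-2-diazoacetates to cis-2-aryl-2,3-dihydrobenzofuran-3-carboxylates. The five-membered oxygen ring is closed as a 1,5-C–H insertion, the ring oxygen and the two ring C carbons being in place beforehand. C2 (S) is set by the choice of benzylic hydrogen that the phthalimido-carboxylate pocket presents to the carbene, and C3 (R) arises in the same event with ester and aryl group on one face, which is the kinetic cis arrangement. The step needs site selectivity and cis selectivity: only the benzylic C–H bond lies within 1,5-reach of the carbene and it is activated by the ether oxygen and the ring D silyloxy group, whereas the furofuran C–H bonds and the ring B bromide are remote. Low temperature in toluene should hold the reaction on the concerted path and keep the epimerisable cis ester intact until step 18.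

Step 18
Reactants: 23 cis ester
Product: 24 [(2S,3S)-cis-7-methoxy-2-ArD-5-(4-ArB-FF-1-yl)-2,3-dihydro-1-benzofuran-3-yl]methanol
Conditions: i-Bu2AlH, CH2Cl2, −78 °C; aq potassium sodium tartrate
Reagents that add atoms: none
Why: Low-temperature aluminium hydride reduction of the ester proceeds without enolisation, so the cis relationship is kept and the only epimerisable centre of the new ring is removed at once.

Step 19
Reactants: 24 cis alcohol
Product: 25 TBS ether of 24
Conditions: TBSCl, imidazole, DMF, rt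
Reagents that add atoms: tert-butylchlorodimethylsilane, CC(C)(C)[Si](C)(C)Cl
Why: Standard silylation of the primary alcohol, which must be masked before acyl activation and boron enolisation.

Step 20
Reactants: 25 ring B bromide
Product: 26 methyl arylacetate on ring B (25 with CH2CO2Me in place of Br)
Conditions: BrZnCH2CO2Me (0.5 M in THF), Pd(dba)2 (5 mol %), P(t-Bu)3 (5 mol %), THF, rt to 50 °C
Reagents that add atoms: (2-methoxy-2-oxoethyl)zinc bromide, COC(=O)C[Zn]Br
Why: Negishi-type α-arylation of a Reformatsky zinc enolate by zerovalent palladium with a bulky electron-rich phosphine, a neutral coupling that tolerates ortho substituents and all silyl ethers.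

Step 21
Reactants: 26 methyl arylacetate
Product: 27 arylacetic acid on ring B (25 with CH2CO2H in place of Br)
Conditions: Me3SnOH, 1,2-dichloroethane, 70 °C; cold 0.1 M HCl wash
Reagents that add atoms: trimethyltin hydroxide, C[Sn](C)(C)O
Why: Organotin-mediated ester hydrolysis under near-neutral conditions avoids both the hydroxide that would cleave aryl silyl ethers and the acid that would ionise the benzylic ethers.

Step 22
Reactants: 27 arylacetic acid; 28 (R)-4-benzyl-2-oxazolidinone
Product: 30 (4R)-4-benzyl-3-(arylacetyl)oxazolidin-2-one, via mixed pivalic anhydride 29 (not isolated)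
Conditions: PivCl, Et3N, THF, −20 °C; then 28, LiCl, rt
Reagents that add atoms: none
Why: Mixed-anhydride activation followed by N-acylation of the oxazolidinone activated by LiCl and Et3N, a one-pot acylation that needs no butyllithium.

Step 23
Reactants: 30 N-arylacetyl oxazolidinone; 8 3-methoxy-4-(triisopropylsilyloxy)benzaldehyde
Product: 32 (4R)-4-benzyl-3-[(2R,3R)-3-hydroxy-3-ArD-2-aryl-propanoyl]oxazolidin-2-one, via dibutylboron Z-enolate 31 (not isolated)
Conditions: Bu2BOTf (1.1 equiv), i-Pr2NEt, CH2Cl2, −78 to 0 °C; then 8, −78 to 0 °C; pH 7 buffer, MeOH, H2O2, 0 °C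
Reagents that add atoms: none
Why: Evans boron aldol: the Z-enolate reacts through a closed Zimmerman–Traxler transition state on the face away from the benzyl group of the (R)-auxiliary, which sets the aryl-bearing carbon as R (the centre that becomes the ketone α-carbon) and the syn carbinol as R.

Step 24
Reactants: 32 aldol adduct
Product: 33 (1R,2S)-1-ArD-2-aryl-propane-1,3-diol
Conditions: LiBH4, MeOH (1 equiv), THF, 0 °C
Reagents that add atoms: none
Why: Reductive removal of the auxiliary by hydride attack at the exocyclic imide carbonyl gives the primary alcohol without enolising the aryl-bearing centre and returns the oxazolidinone.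

Step 25
Reactants: 33 diol
Product: 34 (1R,2S)-3-(tert-butyldimethylsilyloxy)-1-ArD-2-aryl-propan-1-ol
Conditions: TBSCl (1.1 equiv), imidazole, CH2Cl2, 0 °C
Reagents that add atoms: tert-butylchlorodimethylsilane, CC(C)(C)[Si](C)(C)Cl
Why: Steric differentiation lets the primary hydroxyl be silylated in preference to the hindered secondary benzylic one.

Step 26
Reactants: 34 secondary alcohol
Product: 35 (2S)-3-(tert-butyldimethylsilyloxy)-1-ArD-2-aryl-propan-1-one
Conditions: Dess–Martin periodinane, NaHCO3, CH2Cl2, 0 °C to rt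
Reagents that add atoms: none
Why: Buffered hypervalent-iodine oxidation of the benzylic alcohol removes the carbinol stereocentre as planned and should not enolise the adjacent α-aryl centre.

Step 27
Reactants: 35 penta-silylated ketone
Product: 36 CNP0174045.1
Conditions: TBAF, AcOH (1:1), THF, 0 °C to rt
Reagents that add atoms: none
Why: Fluoride cleaves the three aryl TIPS ethers and the two primary TBS ethers in one operation, and acetic acid buffering keeps the medium close to neutral so that the α-aryl β-hydroxy ketone should neither epimerise nor eliminate.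

Compound list

1 | 5-hydroxy-2(5H)-furanone (racemic hemiacetal) | O=C1C=CC(O)O1 | starting material
2 | (−)-menthol, (1R,2S,5R) | CC(C)[C@@H]1CC[C@@H](C)C[C@H]1O | starting material
3 | (5R)-5-[(1R,2S,5R)-menthyloxy]furan-2(5H)-one | CC(C)[C@@H]1CC[C@@H](C)C[C@H]1O[C@H]1C=CC(=O)O1 | intermediate
4 | vanillin | O=Cc1ccc(O)c(OC)c1 | starting material
5 | 4-(allyloxy)-3-methoxybenzaldehyde | O=Cc1ccc(OCC=C)c(OC)c1 | intermediate
6 | 3-allyl-4-hydroxy-5-methoxybenzaldehyde | O=Cc1cc(CC=C)c(O)c(OC)c1 | intermediate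
7 | 2-(3-allyl-4-hydroxy-5-methoxyphenyl)-1,3-dithiane | C=CCc1cc(C2SCCCS2)cc(OC)c1O | intermediate
8 | 3-methoxy-4-(triisopropylsilyloxy)benzaldehyde | O=Cc1ccc(O[Si](C(C)C)(C(C)C)C(C)C)c(OC)c1 | intermediate
9 | [3-methoxy-4-(triisopropylsilyloxy)phenyl]methanol | OCc1ccc(O[Si](C(C)C)(C(C)C)C(C)C)c(OC)c1 | intermediate
10 | 2-(3-allyl-5-methoxy-4-{[3-methoxy-4-(triisopropylsilyloxy)benzyl]oxy}phenyl)-1,3-dithiane | C=CCc1cc(C2SCCCS2)cc(OC)c1OCc1ccc(O[Si](C(C)C)(C(C)C)C(C)C)c(OC)c1 | intermediate
11 | 5-bromovanillin | O=Cc1cc(Br)c(O)c(OC)c1 | starting material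
12 | 3-bromo-5-methoxy-4-(triisopropylsilyloxy)benzaldehyde | O=Cc1cc(Br)c(O[Si](C(C)C)(C(C)C)C(C)C)c(OC)c1 | intermediate
13 | 2-lithio derivative of 10 (not isolated) | [Li]C1(SCCCS1)c1cc(CC=C)c(OCc2ccc(O[Si](C(C)C)(C(C)C)C(C)C)c(OC)c2)c(OC)c1 | intermediate
14 | lithium (4R,5R)-4-(2-ArC-1,3-dithian-2-yl)-5-(menthyloxy)-4,5-dihydrofuran-2-olate (not isolated) | [Li]OC1=C[C@@H](C2(SCCCS2)c2cc(CC=C)c(OCc3ccc(O[Si](C(C)C)(C(C)C)C(C)C)c(OC)c3)c(OC)c2)[C@H](O[C@@H]2C[C@H](C)CC[C@H]2C(C)C)O1 | intermediate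
15 | (3S,4R,5R)-3-[ArB(hydroxy)methyl]-4-(2-ArC-1,3-dithian-2-yl)-5-(menthyloxy)dihydrofuran-2(3H)-one, carbinol epimers | O=C1O[C@@H](O[C@@H]2C[C@H](C)CC[C@H]2C(C)C)[C@H](C2(SCCCS2)c2cc(CC=C)c(OCc3ccc(O[Si](C(C)C)(C(C)C)C(C)C)c(OC)c3)c(OC)c2)[C@H]1C(O)c1cc(Br)c(O[Si](C(C)C)(C(C)C)C(C)C)c(OC)c1 | intermediate
16 | (3S,4R,5R)-4-(ArC-carbonyl)-3-[ArB(hydroxy)methyl]-5-(menthyloxy)dihydrofuran-2(3H)-one, carbinol epimers | O=C1O[C@@H](O[C@@H]2C[C@H](C)CC[C@H]2C(C)C)[C@H](C(=O)c2cc(CC=C)c(OCc3ccc(O[Si](C(C)C)(C(C)C)C(C)C)c(OC)c3)c(OC)c2)[C@H]1C(O)c1cc(Br)c(O[Si](C(C)C)(C(C)C)C(C)C)c(OC)c1 | intermediate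
17 | (2R,3R)-1-ArC-4-ArB-2,3-bis(hydroxymethyl)butane-1,4-diol, epimers at C1 and C4 | OC[C@H](C(O)c1cc(CC=C)c(OCc2ccc(O[Si](C(C)C)(C(C)C)C(C)C)c(OC)c2)c(OC)c1)[C@H](CO)C(O)c1cc(Br)c(O[Si](C(C)C)(C(C)C)C(C)C)c(OC)c1 | intermediate
18 | (1S,3aR,4S,6aR)-1-ArC-4-ArB-tetrahydro-1H,3H-furo[3,4-c]furan | C=CCc1cc([C@H]2OC[C@H]3[C@@H]2CO[C@@H]3c2cc(Br)c(O[Si](C(C)C)(C(C)C)C(C)C)c(OC)c2)cc(OC)c1OCc1ccc(O[Si](C(C)C)(C(C)C)C(C)C)c(OC)c1 | intermediate
19 | 18 with CH2CHO in place of the allyl group | O=CCc1cc([C@H]2OC[C@H]3[C@@H]2CO[C@@H]3c2cc(Br)c(O[Si](C(C)C)(C(C)C)C(C)C)c(OC)c2)cc(OC)c1OCc1ccc(O[Si](C(C)C)(C(C)C)C(C)C)c(OC)c1 | intermediate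
20 | 18 with CH2CO2H in place of the allyl group | OC(=O)Cc1cc([C@H]2OC[C@H]3[C@@H]2CO[C@@H]3c2cc(Br)c(O[Si](C(C)C)(C(C)C)C(C)C)c(OC)c2)cc(OC)c1OCc1ccc(O[Si](C(C)C)(C(C)C)C(C)C)c(OC)c1 | intermediate
21 | 18 with CH2CO2Me in place of the allyl group | COC(=O)Cc1cc([C@H]2OC[C@H]3[C@@H]2CO[C@@H]3c2cc(Br)c(O[Si](C(C)C)(C(C)C)C(C)C)c(OC)c2)cc(OC)c1OCc1ccc(O[Si](C(C)C)(C(C)C)C(C)C)c(OC)c1 | intermediate
22 | furofuran ring C aryldiazoacetate with ortho ring D benzyl ether (18 with C(=N2)CO2Me in place of allyl) | COC(=O)C(=[N+]=[N-])c1cc([C@H]2OC[C@H]3[C@@H]2CO[C@@H]3c2cc(Br)c(O[Si](C(C)C)(C(C)C)C(C)C)c(OC)c2)cc(OC)c1OCc1ccc(O[Si](C(C)C)(C(C)C)C(C)C)c(OC)c1 | intermediate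
23 | methyl (2S,3R)-cis-7-methoxy-2-ArD-5-[(1S,3aR,4S,6aR)-4-ArB-furofuran-1-yl]-2,3-dihydro-1-benzofuran-3-carboxylate | COc1cc([C@H]2OC[C@H]3[C@@H]2CO[C@@H]3c2cc(OC)c3c(c2)[C@@H](C(=O)OC)[C@@H](c2ccc(O[Si](C(C)C)(C(C)C)C(C)C)c(OC)c2)O3)cc(Br)c1O[Si](C(C)C)(C(C)C)C(C)C | intermediate
24 | (2S,3S)-cis 3-hydroxymethyl analogue of 23 | COc1cc([C@H]2OC[C@H]3[C@@H]2CO[C@@H]3c2cc(OC)c3c(c2)[C@@H](CO)[C@@H](c2ccc(O[Si](C(C)C)(C(C)C)C(C)C)c(OC)c2)O3)cc(Br)c1O[Si](C(C)C)(C(C)C)C(C)C | intermediate
25 | TBS ether of 24 | COc1cc([C@H]2OC[C@H]3[C@@H]2CO[C@@H]3c2cc(OC)c3c(c2)[C@@H](CO[Si](C)(C)C(C)(C)C)[C@@H](c2ccc(O[Si](C(C)C)(C(C)C)C(C)C)c(OC)c2)O3)cc(Br)c1O[Si](C(C)C)(C(C)C)C(C)C | intermediate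
26 | 25 with CH2CO2Me in place of Br on ring B | COc1cc([C@H]2OC[C@H]3[C@@H]2CO[C@@H]3c2cc(OC)c3c(c2)[C@@H](CO[Si](C)(C)C(C)(C)C)[C@@H](c2ccc(O[Si](C(C)C)(C(C)C)C(C)C)c(OC)c2)O3)cc(CC(=O)OC)c1O[Si](C(C)C)(C(C)C)C(C)C | intermediate
27 | 25 with CH2CO2H in place of Br on ring B | COc1cc([C@H]2OC[C@H]3[C@@H]2CO[C@@H]3c2cc(OC)c3c(c2)[C@@H](CO[Si](C)(C)C(C)(C)C)[C@@H](c2ccc(O[Si](C(C)C)(C(C)C)C(C)C)c(OC)c2)O3)cc(CC(=O)O)c1O[Si](C(C)C)(C(C)C)C(C)C | intermediate
28 | (R)-4-benzyl-2-oxazolidinone | O=C1N[C@H](Cc2ccccc2)CO1 | starting material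
29 | mixed anhydride of 27 with pivalic acid (not isolated) | COc1cc([C@H]2OC[C@H]3[C@@H]2CO[C@@H]3c2cc(OC)c3c(c2)[C@@H](CO[Si](C)(C)C(C)(C)C)[C@@H](c2ccc(O[Si](C(C)C)(C(C)C)C(C)C)c(OC)c2)O3)cc(CC(=O)OC(=O)C(C)(C)C)c1O[Si](C(C)C)(C(C)C)C(C)C | intermediate
30 | (4R)-4-benzyl-3-(arylacetyl)oxazolidin-2-one from 27 | COc1cc([C@H]2OC[C@H]3[C@@H]2CO[C@@H]3c2cc(OC)c3c(c2)[C@@H](CO[Si](C)(C)C(C)(C)C)[C@@H](c2ccc(O[Si](C(C)C)(C(C)C)C(C)C)c(OC)c2)O3)cc(CC(=O)N4C(=O)OC[C@H]4Cc4ccccc4)c1O[Si](C(C)C)(C(C)C)C(C)C | intermediate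
31 | dibutylboron (Z)-enolate of 30 (not isolated) | COc1cc([C@H]2OC[C@H]3[C@@H]2CO[C@@H]3c2cc(OC)c3c(c2)[C@@H](CO[Si](C)(C)C(C)(C)C)[C@@H](c2ccc(O[Si](C(C)C)(C(C)C)C(C)C)c(OC)c2)O3)cc(/C=C(\OB(CCCC)CCCC)N4C(=O)OC[C@H]4Cc4ccccc4)c1O[Si](C(C)C)(C(C)C)C(C)C | intermediate
32 | (4R)-4-benzyl-3-[(2R,3R)-3-hydroxy-3-ArD-2-(ring B aryl)propanoyl]oxazolidin-2-one, syn aldol | COc1cc([C@H]2OC[C@H]3[C@@H]2CO[C@@H]3c2cc(OC)c3c(c2)[C@@H](CO[Si](C)(C)C(C)(C)C)[C@@H](c2ccc(O[Si](C(C)C)(C(C)C)C(C)C)c(OC)c2)O3)cc([C@@H](C(=O)N4C(=O)OC[C@H]4Cc4ccccc4)[C@@H](O)c4ccc(O[Si](C(C)C)(C(C)C)C(C)C)c(OC)c4)c1O[Si](C(C)C)(C(C)C)C(C)C | intermediate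
33 | (1R,2S)-1-ArD-2-(ring B aryl)propane-1,3-diol | COc1cc([C@H]2OC[C@H]3[C@@H]2CO[C@@H]3c2cc(OC)c3c(c2)[C@@H](CO[Si](C)(C)C(C)(C)C)[C@@H](c2ccc(O[Si](C(C)C)(C(C)C)C(C)C)c(OC)c2)O3)cc([C@@H](CO)[C@@H](O)c4ccc(O[Si](C(C)C)(C(C)C)C(C)C)c(OC)c4)c1O[Si](C(C)C)(C(C)C)C(C)C | intermediate
34 | primary TBS ether of 33, (1R,2S) | COc1cc([C@H]2OC[C@H]3[C@@H]2CO[C@@H]3c2cc(OC)c3c(c2)[C@@H](CO[Si](C)(C)C(C)(C)C)[C@@H](c2ccc(O[Si](C(C)C)(C(C)C)C(C)C)c(OC)c2)O3)cc([C@@H](CO[Si](C)(C)C(C)(C)C)[C@@H](O)c4ccc(O[Si](C(C)C)(C(C)C)C(C)C)c(OC)c4)c1O[Si](C(C)C)(C(C)C)C(C)C | intermediate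
35 | (2S)-ketone from 34 (target with three aryl TIPS and two primary TBS ethers) | COc1cc([C@H]2OC[C@H]3[C@@H]2CO[C@@H]3c2cc(OC)c3c(c2)[C@@H](CO[Si](C)(C)C(C)(C)C)[C@@H](c2ccc(O[Si](C(C)C)(C(C)C)C(C)C)c(OC)c2)O3)cc([C@@H](CO[Si](C)(C)C(C)(C)C)C(=O)c4ccc(O[Si](C(C)C)(C(C)C)C(C)C)c(OC)c4)c1O[Si](C(C)C)(C(C)C)C(C)C | intermediate
36 | CNP0174045.1 | COc1cc(C(=O)[C@H](CO)c2cc([C@H]3OC[C@H]4[C@@H]3CO[C@@H]4c3cc(OC)c4c(c3)[C@@H](CO)[C@@H](c3ccc(O)c(OC)c3)O4)cc(OC)c2O)ccc1O | target

Total step count: 27
Longest linear sequence: 23 steps (vanillin 4 through steps 2, 3, 4, 7 and 9 to 27)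

Three steps most likely to fail

Step 17 (key step). What may go wrong: the electron-rich ring D may divert the concerted insertion into a stepwise hydride-transfer path, which erodes cis control. The catalyst may also discriminate poorly between the two benzylic hydrogens on this large substrate, which erodes facial control. The fallback changes the source of stereocontrol from catalyst induction to separation. Setting out from 22, the insertion is run with achiral Rh2(OAc)4 in CH2Cl2. Because the furofuran is already enantiopure, the two cis esters that should form, 23 and the methyl (2R,3S) cis ester F1, are diastereomers and are parted by preparative HPLC. Compound 23 rejoins the route at step 18.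

Step 12. What may go wrong: ionisation of the acid-labile p-silyloxybenzyl aryl ether may compete with ionisation of the two carbinols, so that the ring D benzyl group is lost or transferred to an arene before both rings are closed. The fallback treats that benzyl ether as sacrificial. Setting out from 17, TFA with pentamethylbenzene as cation scavenger in CH2Cl2 at 0 °C closes both rings and removes the benzyl group on purpose, giving the furofuran phenol F2. Mitsunobu etherification of F2 with alcohol 9 (PPh3, DIAD, THF) then returns to 18.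

Step 27. What may go wrong: during the hours that the primary TBS ethers need, the basicity of fluoride and of the liberated phenoxides may enolise the α-aryl ketone. That would lead to epimerisation at the α-carbon, β-elimination of the silyloxy group or retro-aldol loss of formaldehyde. The fallback is an orthogonal two-stage unmasking through an isolated intermediate. Setting out from 35, HF·pyridine buffered with pyridine in THF removes only the two primary TBS ethers while all three phenols are still capped, giving the tris-TIPS keto diol F3. A brief treatment of F3 with TBAF/AcOH at 0 °C, which should cleave aryl silyl ethers within minutes, returns to 36.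

Further compounds

F1 | step 17 | methyl (2R,3S)-cis diastereomer of 23 | COc1cc([C@H]2OC[C@H]3[C@@H]2CO[C@@H]3c2cc(OC)c3c(c2)[C@H](C(=O)OC)[C@H](c2ccc(O[Si](C(C)C)(C(C)C)C(C)C)c(OC)c2)O3)cc(Br)c1O[Si](C(C)C)(C(C)C)C(C)C
F2 | step 12 | (1S,3aR,4S,6aR)-1-(3-allyl-4-hydroxy-5-methoxyphenyl)-4-ArB-tetrahydro-1H,3H-furo[3,4-c]furan | C=CCc1cc([C@H]2OC[C@H]3[C@@H]2CO[C@@H]3c2cc(Br)c(O[Si](C(C)C)(C(C)C)C(C)C)c(OC)c2)cc(OC)c1O
F3 | step 27 | 35 with both primary hydroxyls free and the three aryl TIPS ethers in place | COc1cc([C@H]2OC[C@H]3[C@@H]2CO[C@@H]3c2cc(OC)c3c(c2)[C@@H](CO)[C@@H](c2ccc(O[Si](C(C)C)(C(C)C)C(C)C)c(OC)c2)O3)cc([C@@H](CO)C(=O)c4ccc(O[Si](C(C)C)(C(C)C)C(C)C)c(OC)c4)c1O[Si](C(C)C)(C(C)C)C(C)C
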